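**Retrosynthetic overview** (locants: C1 lavandulyl bridgehead, C2 ketone, C3 benzoyl carbon, C4 methoxy carbon, C5 prenyl bridgehead, C6 CMe2, C7 prenyl methine, C8 CH2, C9 bridge ketone; C1′–C3′ first lavandulyl carbons; ring A = C1–C8–C7–C6–C5–C9, ring B = C1–C2–C3–C4–C5–C9)
1. Feature: C1 is a malonate carbon. Its two acyl carbons are C2 and C9, and its two chains C8–C7(prenyl)–C6 and C1′–C2′(prenyl)–C(isopropenyl) are the same CH2–CH(prenyl)–C(=O)X unit with the same configuration at C7 and C2′, i.e. a 4,4-diacylpimelate.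
2. Last bond C5–C6 (ring A): acid-induced closure of one of two identical (R)-lavandulyl arms onto C5 of a 4,9-dimethoxy dienone; the O9 methyl is lost and the O4 methyl stays.
3. Ring B: Claisen acylation of the dianion of prenylated benzoylacetone by the bis-lavandulyl malonate (C9–C5), then Dieckmann-type closure (C2–C3).
4. Both isopropenyl groups come from the two imide carbonyls via thioester and methyl ketone.
5. C7–CH2 and C2′–C3′ are made together by double auxiliary-controlled prenylation of a bis-imide obtained by double Michael addition of dimethyl malonate to the N-acryloyl oxazolidinone. Ring order: B, then A.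

Key step: step 3

Assumption: the bis-enol ether of the ring B trione is taken to be the linearly conjugated 2-oxo-4,9-dimethoxy isomer, the enolisation pattern of lupulone-type acyl triketones; the fallback for step 10 covers the other outcome.

**Step 1**
Reactants: 1 (R)-4-benzyl-2-oxazolidinone; 2 acryloyl chloride
Product: 4 (R)-3-acryloyl-4-benzyloxazolidin-2-one, via N-bromomagnesio oxazolidinone 3 (not isolated)
Conditions: MeMgBr (1.0 equiv), THF, 0 °C; then 2, −78 → 0 °C
Reagents that add atoms: none
Why: N-acylation of the magnesium amide of the carbamate by an acid chloride at low temperature, where the weakly nucleophilic magnesium salt should not add to the acrylate in conjugate fashion; the auxiliary stereocentre is not touched.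

**Step 2**
Reactants: 5 dimethyl malonate; 4 (2.1 equiv)
Product: 7 dimethyl 2,2-bis[3-((4R)-4-benzyl-2-oxooxazolidin-3-yl)-3-oxopropyl]malonate, via mono-Michael adduct 6 (not isolated)
Conditions: Cs2CO3 (0.2 equiv), MeCN, 0 → 23 °C
Reagents that add atoms: none
Why: base-catalysed double Michael addition, in which the malonate carbanion adds to the acryloyl imide, the resulting imide enolate is protonated by malonate C–H, and the still acidic mono-adduct adds to a second acceptor to make the quaternary C1 with two identical arms; no stereocentre is formed.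

**Step 3**
Reactants: 7; 8 prenyl bromide (5 equiv)
Product: 10 dimethyl 2,2-bis{(2R)-2-[(4R)-4-benzyl-2-oxooxazolidine-3-carbonyl]-5-methylhex-4-en-1-yl}malonate, via bis(sodium Z-enolate) 9 (not isolated)
Conditions: NaN(SiMe3)2 (2.3 equiv), THF, −78 °C (7 added to the base); then 8, −78 → −45 °C
Reagents that add atoms: none
Why: NaN(SiMe3)2 removes the α-proton of each imide to give the sodium-chelated Z-enolate (Na bridging the enolate oxygen and the oxazolidinone carbonyl), and each enolate carbon displaces bromide from prenyl bromide by SN2, forming C7–CH2 and C2′–C3′. The closest known reaction is the Evans asymmetric alkylation of N-acyloxazolidinone sodium enolates with allylic halides, here run at both ends of one chain. No ring is closed. C7 and C2′ are each controlled by the (R)-4-benzyl group of their own auxiliary, which covers one enolate face so that the bromide enters from the other; because both centres have the same sense, the same auxiliary enantiomer should give R at both. The step needs facial selectivity at two enolates and complete bis-enolisation before alkylation: the first is secured by the rigid chelate, the second by adding 7 to excess base at −78 °C, so that no mono-enolate remains to attack the other imide in a six-membered Claisen closure (the malonate esters are only a four-membered closure away and carry no α-hydrogen). A stereochemical error at one end gives a separable diastereomer, so the C2-symmetric major product should be of higher enantiomeric purity than a single alkylation would give.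

**Step 4**
Reactants: 10
Product: 11 dimethyl 2,2-bis[(2R)-2-(ethylsulfanylcarbonyl)-5-methylhex-4-en-1-yl]malonate
Conditions: EtSH, n-BuLi, THF, 0 °C
Reagents that add atoms: ethanethiol, CCS (used as LiSEt)
Why: thiolate transacylation of an N-acyloxazolidinone, in which the soft lithium thiolate attacks the exocyclic imide carbonyl and the oxazolidinone anion leaves; the weakly basic conditions should leave C7, C2′ and the hindered methyl esters untouched.

**Step 5**
Reactants: 11
Product: 12 dimethyl 2,2-bis[(2R)-2-acetyl-5-methylhex-4-en-1-yl]malonate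
Conditions: Me2CuLi (from MeLi and CuI), Et2O, −78 °C
Reagents that add atoms: lithium dimethylcuprate, [Li+].C[Cu-]C (made from methyllithium, [Li]C, and CuI)
Why: acyl substitution of a thioester by a Gilman cuprate, which stops at the ketone at −78 °C and does not touch esters or enolise the α-stereocentres.

**Step 6**
Reactants: 12
Product: 13 dimethyl 2,2-bis[(2R)-5-methyl-2-(prop-1-en-2-yl)hex-4-en-1-yl]malonate (bis[(R)-lavandulyl]malonate)
Conditions: Zn, CH2Br2, TiCl4, THF/CH2Cl2, 0 → 23 °C
Reagents that add atoms: dibromomethane, BrCBr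
Why: Takai–Lombardo methylenation, whose non-basic gem-dimetallic reagent converts ketones but not esters into 1,1-disubstituted alkenes without epimerising the adjacent stereocentres.

**Step 7**
Reactants: 14 benzoylacetone; 8 prenyl bromide
Product: 16 7-methyl-1-phenyloct-6-ene-1,3-dione, via dilithio dianion of benzoylacetone 15 (not isolated)
Conditions: LiN(iPr)2 (2.1 equiv), THF, 0 °C; then 8, 0 °C; aq. HCl
Reagents that add atoms: none
Why: γ-alkylation of a 1,3-diketone dianion, whose terminal carbanion is far more nucleophilic than the central carbon and displaces the allylic bromide by SN2.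

**Step 8**
Reactants: 13; 16 (3 equiv)
Product: 18 methyl 4-(3-methylbut-2-en-1-yl)-3,5,7-trioxo-7-phenyl-2,2-bis[(2R)-5-methyl-2-(prop-1-en-2-yl)hex-4-en-1-yl]heptanoate (C4 of the chain enolised, configuration not defined), via dilithio dianion of the diketone 17 (not isolated)
Conditions: 16, LiN(iPr)2 (6 equiv), THF, −78 → 0 °C; then 13, 0 → 40 °C; aq. HCl
Reagents that add atoms: none
Why: Claisen condensation in the form of γ-acylation of a 1,3-diketone dianion by an ester, forming C9–C5; the malonate has no α-hydrogen and can only act as acyl donor, and excess dianion absorbs the acidic triketone, whose polyanion shields the second ester from a further intermolecular attack.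

**Step 9**
Reactants: 18
Product: 19 2-benzoyl-3,5-dihydroxy-4-(3-methylbut-2-en-1-yl)-6,6-bis[(2R)-5-methyl-2-(prop-1-en-2-yl)hex-4-en-1-yl]cyclohexa-2,4-dien-1-one (enol form of the ring B trione)
Conditions: NaOMe, MeOH, 65 °C; aq. HCl
Reagents that add atoms: none
Why: intramolecular Claisen (Dieckmann-type) condensation in which C3 of the triketonate attacks the remaining ester carbon C2 in a six-membered closure; under equilibrating methoxide conditions any enol lactone from O-acylation should reopen and the delocalised anion of the acyl trione is the sink, while C1 stays non-stereogenic because its arms are identical.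

**Step 10**
Reactants: 19
Product: 21 2-benzoyl-3,5-dimethoxy-4-(3-methylbut-2-en-1-yl)-6,6-bis[(2R)-5-methyl-2-(prop-1-en-2-yl)hex-4-en-1-yl]cyclohexa-2,4-dien-1-one (4,9-di-O-methyl ether in target numbering), via 9-O-methyl ether 20 (not isolated)
Conditions: Me3SiCHN2 (excess), PhMe/MeOH, 0 → 23 °C
Reagents that add atoms: trimethylsilyldiazomethane, C[Si](C)(C)C=[N+]=[N-]
Why: O-methylation of enolic hydroxyl groups by a diazoalkane, in which the free vinylogous-acid OH at C9 should react first and the benzoyl-chelated O4–H second, giving the linear dienone in which both methoxy groups are conjugated with both the C2 carbonyl and the benzoyl group.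

**Step 11**
Reactants: 21
Product: 22 (1R,5R,7R)-3-benzoyl-4-methoxy-6,6-dimethyl-1-[(2R)-5-methyl-2-(prop-1-en-2-yl)hex-4-en-1-yl]-5,7-bis(3-methylbut-2-en-1-yl)bicyclo[3.3.1]non-3-ene-2,9-dione (target)
Conditions: HCO2H, CH2Cl2, 0 → 23 °C
Reagents that add atoms: none
Why: biomimetic cationic cyclisation (alkylation of an enol ether by a tertiary carbocation), in which Markovnikov protonation of one isopropenyl group gives the C6 cation, C5 (the terminus of the dienol ether; C3 is deactivated by two acyl groups and the oxygens are capped) forms C5–C6, and formate removes the methyl from the C9 oxocarbenium to give the bridge ketone; C1 and C5 are set together because only one of the two diastereotopic (R)-arms reaches C5 through a chair with the C7 prenyl group equatorial, which should give the 7-exo (1R,5R) isomer.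

**Compound list**
1 | (R)-4-benzyl-2-oxazolidinone | O=C1N[C@H](Cc2ccccc2)CO1 | starting material
2 | acryloyl chloride | C=CC(=O)Cl | starting material
3 | N-bromomagnesio salt of 1 | O=C1[N-][C@H](Cc2ccccc2)CO1.[Mg+2].[Br-] | intermediate (not isolated)
4 | (R)-3-acryloyl-4-benzyloxazolidin-2-one | C=CC(=O)N1C(=O)OC[C@H]1Cc1ccccc1 | intermediate
5 | dimethyl malonate | COC(=O)CC(=O)OC | starting material
6 | dimethyl 2-[3-((4R)-4-benzyl-2-oxooxazolidin-3-yl)-3-oxopropyl]malonate | COC(=O)C(CCC(=O)N1C(=O)OC[C@H]1Cc1ccccc1)C(=O)OC | intermediate (not isolated)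
7 | dimethyl 2,2-bis[3-((4R)-4-benzyl-2-oxooxazolidin-3-yl)-3-oxopropyl]malonate | COC(=O)C(CCC(=O)N1C(=O)OC[C@H]1Cc1ccccc1)(CCC(=O)N1C(=O)OC[C@H]1Cc1ccccc1)C(=O)OC | intermediate
8 | prenyl bromide | CC(C)=CCBr | starting material
9 | bis(sodium Z-enolate) of 7 | COC(=O)C(C/C=C(\[O-])N1C(=O)OC[C@H]1Cc1ccccc1)(C/C=C(\[O-])N1C(=O)OC[C@H]1Cc1ccccc1)C(=O)OC.[Na+].[Na+] | intermediate (not isolated)
10 | dimethyl 2,2-bis{(2R)-2-[(4R)-4-benzyl-2-oxooxazolidine-3-carbonyl]-5-methylhex-4-en-1-yl}malonate | COC(=O)C(C[C@@H](CC=C(C)C)C(=O)N1C(=O)OC[C@H]1Cc1ccccc1)(C[C@@H](CC=C(C)C)C(=O)N1C(=O)OC[C@H]1Cc1ccccc1)C(=O)OC | intermediate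
11 | dimethyl 2,2-bis[(2R)-2-(ethylsulfanylcarbonyl)-5-methylhex-4-en-1-yl]malonate | COC(=O)C(C[C@@H](CC=C(C)C)C(=O)SCC)(C[C@@H](CC=C(C)C)C(=O)SCC)C(=O)OC | intermediate
12 | dimethyl 2,2-bis[(2R)-2-acetyl-5-methylhex-4-en-1-yl]malonate | COC(=O)C(C[C@@H](CC=C(C)C)C(C)=O)(C[C@@H](CC=C(C)C)C(C)=O)C(=O)OC | intermediate
13 | dimethyl 2,2-bis[(2R)-5-methyl-2-(prop-1-en-2-yl)hex-4-en-1-yl]malonate | COC(=O)C(C[C@@H](CC=C(C)C)C(C)=C)(C[C@@H](CC=C(C)C)C(C)=C)C(=O)OC | intermediate
14 | benzoylacetone | CC(=O)CC(=O)c1ccccc1 | starting material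
15 | dilithio dianion of 14 | C=C([O-])C=C([O-])c1ccccc1.[Li+].[Li+] | intermediate (not isolated)
16 | 7-methyl-1-phenyloct-6-ene-1,3-dione | CC(C)=CCCC(=O)CC(=O)c1ccccc1 | intermediate
17 | dilithio dianion of 16 | CC(C)=CCC=C([O-])C=C([O-])c1ccccc1.[Li+].[Li+] | intermediate (not isolated)
18 | methyl 4-(3-methylbut-2-en-1-yl)-3,5,7-trioxo-7-phenyl-2,2-bis[(2R)-5-methyl-2-(prop-1-en-2-yl)hex-4-en-1-yl]heptanoate | COC(=O)C(C[C@@H](CC=C(C)C)C(C)=C)(C[C@@H](CC=C(C)C)C(C)=C)C(=O)C(CC=C(C)C)C(=O)CC(=O)c1ccccc1 | intermediate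
19 | 2-benzoyl-3,5-dihydroxy-4-(3-methylbut-2-en-1-yl)-6,6-bis[(2R)-5-methyl-2-(prop-1-en-2-yl)hex-4-en-1-yl]cyclohexa-2,4-dien-1-one | O=C1C(C(=O)c2ccccc2)=C(O)C(CC=C(C)C)=C(O)C1(C[C@@H](CC=C(C)C)C(C)=C)C[C@@H](CC=C(C)C)C(C)=C | intermediate
20 | 2-benzoyl-3-hydroxy-5-methoxy-4-(3-methylbut-2-en-1-yl)-6,6-bis[(2R)-5-methyl-2-(prop-1-en-2-yl)hex-4-en-1-yl]cyclohexa-2,4-dien-1-one | O=C1C(C(=O)c2ccccc2)=C(O)C(CC=C(C)C)=C(OC)C1(C[C@@H](CC=C(C)C)C(C)=C)C[C@@H](CC=C(C)C)C(C)=C | intermediate (not isolated)
21 | 2-benzoyl-3,5-dimethoxy-4-(3-methylbut-2-en-1-yl)-6,6-bis[(2R)-5-methyl-2-(prop-1-en-2-yl)hex-4-en-1-yl]cyclohexa-2,4-dien-1-one | O=C1C(C(=O)c2ccccc2)=C(OC)C(CC=C(C)C)=C(OC)C1(C[C@@H](CC=C(C)C)C(C)=C)C[C@@H](CC=C(C)C)C(C)=C | intermediate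
22 | (1R,5R,7R)-3-benzoyl-4-methoxy-6,6-dimethyl-1-[(2R)-5-methyl-2-(prop-1-en-2-yl)hex-4-en-1-yl]-5,7-bis(3-methylbut-2-en-1-yl)bicyclo[3.3.1]non-3-ene-2,9-dione | C=C(C)[C@H](CC=C(C)C)C[C@@]12C[C@@H](CC=C(C)C)C(C)(C)[C@@](CC=C(C)C)(C1=O)C(OC)=C(C(=O)c1ccccc1)C2=O | target

**Step count:** 11 steps in total; longest linear sequence 10 steps (steps 1–6 and 8–11); step 7 is a one-step branch.

**Steps most likely to fail**

Step 11. The acid may protonate other sites (prenyl groups, C5 of the dienol ether), the C2 carbonyl oxygen may capture the cation, or the spare isopropenyl group may isomerise or cyclise. Fallback, from 21 back to 22: the C6 cation is generated without Brønsted acid by cobalt-hydride hydrogen-atom transfer and oxidation (radical–polar crossover), using the cobalt salen complex Co(C16H14N2O2) (divalent cobalt) as catalyst with 1-fluoro-2,4,6-trimethylpyridinium tetrafluoroborate and PhSiH3 in CH2Cl2 at 0 °C. Hydrogen-atom transfer should act on the 1,1-disubstituted alkenes only; C5 closes as before and the C9 oxocarbenium loses its methyl as methanol on aqueous work-up. No new compound lies on this path.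

Step 8. Attack of a secondary carbanion on a neopentyl-type ester may be too slow, so that the dianion decomposes or retro-Claisen cleavage wins. Fallback, from 13 back to 19: the dianion 15 of benzoylacetone 14, a primary carbanion, is acylated by 13 to give methyl 3,5,7-trioxo-7-phenyl-2,2-bis[(2R)-5-methyl-2-(prop-1-en-2-yl)hex-4-en-1-yl]heptanoate F1. NaOMe/MeOH closes F1 to 2-benzoyl-3,5-dihydroxy-6,6-bis[(2R)-5-methyl-2-(prop-1-en-2-yl)hex-4-en-1-yl]cyclohexa-2,4-dien-1-one F2. The one remaining ring CH (C5) of F2 is then C-alkylated with prenyl bromide 8 (NaOMe, MeOH, 0 °C), the alkylation used to make lupulone-type triketones, to reach 19.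

Step 10. The second methyl group may go to O2 instead of O4, or carbon may be methylated, giving the wrong bis-enol ether. Fallback, from 19 back to 22: 19 is treated with one equivalent of Me3SiCHN2 and the 9-O-methyl ether 20 is isolated. The formic acid closure is run on 20, where the C9 enol ether still activates C5 and is lost as methyl formate, to give the bicyclic enol (1R,5R,7R)-3-benzoyl-4-hydroxy-6,6-dimethyl-1-[(2R)-5-methyl-2-(prop-1-en-2-yl)hex-4-en-1-yl]-5,7-bis(3-methylbut-2-en-1-yl)bicyclo[3.3.1]non-3-ene-2,9-dione F3. F3 is methylated last (Me3SiCHN2) and 22 is separated from the 2-O-methyl regioisomer F4, which is returned to F3 with LiCl in DMSO at 120 °C and methylated again.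

**Further compounds**
F1 | step 8 | methyl 3,5,7-trioxo-7-phenyl-2,2-bis[(2R)-5-methyl-2-(prop-1-en-2-yl)hex-4-en-1-yl]heptanoate | COC(=O)C(C[C@@H](CC=C(C)C)C(C)=C)(C[C@@H](CC=C(C)C)C(C)=C)C(=O)CC(=O)CC(=O)c1ccccc1
F2 | step 8 | 2-benzoyl-3,5-dihydroxy-6,6-bis[(2R)-5-methyl-2-(prop-1-en-2-yl)hex-4-en-1-yl]cyclohexa-2,4-dien-1-one | O=C1C(C(=O)c2ccccc2)=C(O)C=C(O)C1(C[C@@H](CC=C(C)C)C(C)=C)C[C@@H](CC=C(C)C)C(C)=C
F3 | step 10 | (1R,5R,7R)-3-benzoyl-4-hydroxy-6,6-dimethyl-1-[(2R)-5-methyl-2-(prop-1-en-2-yl)hex-4-en-1-yl]-5,7-bis(3-methylbut-2-en-1-yl)bicyclo[3.3.1]non-3-ene-2,9-dione | C=C(C)[C@H](CC=C(C)C)C[C@@]12C[C@@H](CC=C(C)C)C(C)(C)[C@@](CC=C(C)C)(C1=O)C(O)=C(C(=O)c1ccccc1)C2=O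
F4 | step 10 | 2-O-methyl regioisomer of 22: 3-benzoyl-2-methoxy-6,6-dimethyl-1-[(2R)-5-methyl-2-(prop-1-en-2-yl)hex-4-en-1-yl]-5,7-bis(3-methylbut-2-en-1-yl)bicyclo[3.3.1]non-2-ene-4,9-dione, same spatial arrangement as 22 (CIP 1S,5S,7R) | C=C(C)[C@H](CC=C(C)C)C[C@@]12C[C@@H](CC=C(C)C)C(C)(C)[C@@](CC=C(C)C)(C1=O)C(=O)C(C(=O)c1ccccc1)=C2OC
F0 | step 11 | none | none
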